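The numbers in the tables stem from a simulated flask for an exercise; the scatter is artificial.

1. The eta and alpha runs look nearly the same: each starts from 20 mM of Q, with 0.47 equiv of J in eta and 0.71 equiv in alpha. But at 8.00 min, eta still holds Q 28%, and alpha holds 9%.

| run | time / min | G / % | Q / % |
|---|---|---|---|
| eta | 1.00 | 3 | 62 |
| eta | 3.00 | 16 | 40 |
| eta | 5.00 | 21 | 30 |
| eta | 8.00 | 25 | 28 |
| alpha | 2.00 | 13 | 34 |
| alpha | 4.00 | 25 | 17 |
| alpha | 6.00 | 32 | 13 |
| alpha | 8.00 | 35 | 9 |

(standard deviation of a reading: 1.5 percentage points)

2. Eta's Q falls 22 percentage points from 1.00 min to 3.00 min, but 2 points from 5.00 min to 8.00 min, with each reading good to 1.5 points. These readings look like a stall, as if eta's J were used up.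

3. Count turnovers. Eta's count, the fraction of Q lost over the equivalents of J charged, is 1.53. Alpha's turnover count, reckoned the same way, is 1.28. Any J left over would raise either count. At eta's count, alpha's J could carry 109% of the Q charged, which is more than the charge. So eta's end lies where its J stops, because its charge carries less than the Q, while alpha's Q goes on down.

4. The new flasks:

all flasks: Q 20 mM
- eta: J 0.47 equiv; run made earlier
- alpha: J 0.71 equiv; run made earlier
- Tuesday's: J 0.950 equiv; time 40 min
- Saturday's: J 0.950 equiv; time 10 min
- Thursday's: J 0.950 equiv; time 20 min

* which of the two there is more of at the end, counted by the Q in each, Tuesday's (G / D)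
* which of the two there is more of at the end, counted by the Q in each, Saturday's (G / D)
* which of the two there is more of at the end, counted by the Q in each, Thursday's (G / D)
* final G, as a percentage of the Q charged, in Tuesday's
* final G, as a percentage of the Q charged, in Saturday's
* final G, as a percentage of the Q charged, in Thursday's

- in percentages every species weighs as the Q in it: one D counts as two

My own reckoning assumes a count no higher than alpha's. With 0.950 equiv of J charged, Q is the limiting reagent if the count stays above 1.05; alpha's 1.28 stands above that, but the assumption sets no lower limit on the count, so this stays open. Each J takes one Q and some take a second, so D, counted by its two Q, is the Q lost minus the J used, doubled. With Q gone and the count at alpha's, that gives D about 44.0%, and a lower count gives less, leaving 56.0% or more for G and whatever has not yet become G. I call G ahead at each time.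

5. The forecast gives G 51% for Tuesday's, 45% for Saturday's and 48% for Thursday's. It puts G ahead on Tuesday's, but D on Saturday's and D on Thursday's, which differs from my call. It adds: “The G versus D calls are close.”

6. What the flasks hold:

    Q + Z → D (k = 0.339 M⁻¹ s⁻¹)
    Z ⇌ G (K = 5.28, k = 0.00508 s⁻¹)
    Q ⇌ L (K = 0.420, k = 8.31 × 10⁻⁴ s⁻¹)
    Q + J → Z (k = 1.02 M⁻¹ s⁻¹)

G ends at 55.3% in Tuesday's, 50.1% in Saturday's and 54.1% in Thursday's. Saturday's still holds Z 12.9% at 10.0 min, and its G stands at 55.5% after 100 min. Counted on J actually used, Tuesday's gives 1.21, lower than alpha's 1.28, and its D of 33.8% lies under the reckoned 44.0%. The neighbouring flask with 1.60 equiv of J counts 1.12, and its D stands at 19.8%.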